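All runs were computed from invented constants.

A wait cannot turn into Q more X than still stands in the flask, unless some other species hands material back, so the question for the flask at 2.5 h is its feed, the X left there, and what the readings would have to show for that feed to make an option worthwhile.

in all of them: X 0.10 M

| run | J | temperature | remark | time |
|---|---|---|---|---|
| zeta | 1.2 equiv | 0 °C | the very flask that is asked about, followed so far |  |
| beta | 0.80 equiv | −5 °C | run made earlier |  |
| flask | 1.20 equiv | 0 °C |  | 2.5 h |

| run | time / min | Q / % | X / % |
|---|---|---|---|
| zeta | 25.0 | 53 | 9 |
| zeta | 50.0 | 59 | 3 |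
| zeta | 80.0 | 56 | 0 |
| zeta | 90.0 | 57 | 0 |
| zeta | 120 | 56 | 0 |
| beta | 0.667 | 4 | 93 |
| beta | 1.33 | 4 | 86 |
| beta | 2.00 | 9 | 77 |
| beta | 2.50 | 11 | 75 |
| beta | 3.00 | 11 | 73 |

(standard deviation of a reading: 1.5 percentage points)

- Saturday's: at 2.5 h add J, 100 % of the amount charged, then wait 50 min
- Sunday's: at 2.5 h raise the temperature by 20 K, then wait 50 min
- Friday's: change nothing and wait 50 min more
- Tuesday's: at 2.5 h take out 90 % of the Q then present, then wait 50 min

- what is taken out of Q is counted as made
- additions bring no volume worth counting

- Q, in percent of the X first charged, at 2.5 h
- the option that brings most further Q ("none" if no option brings more than 2 percentage points) (Saturday's / Sunday's / Friday's / Tuesday's / none)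
- Q present, with what was taken out counted in, in percent of the X first charged, after Friday's
- Q present, with what was taken out counted in, in percent of the X first charged, after Tuesday's

In the zeta run, which is this very flask followed so far, [X] reads 9 % at 25.0 min and 3 % at 50.0 min, and with J charged in excess this tail is treated as a pseudo-first-order decay, which gives a reading of 22.8 min for the tail constant, the time in which [X] falls by a factor of e. Carried on to 2.5 h, that constant leaves a feed of 0.0370 %. Turned round, a feed equal to the margin of 2 percentage points would need a constant of 247 min, ten times the one read, and going round once more with that constant puts X at 2.26 % at 120 min, where the reading is 0 % with a scatter of 1.5 points. The reckoned feed therefore stays below the margin, and, provided the missing material gives nothing back, this reckoning names none of the options and holds Q near the mean of the late readings, 56.3 %.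

The forecast gave 57 % at 2.5 h, 57 % after Friday's, 77 % after Tuesday's and Tuesday's as the best option, on the view that “the plateau looks like an equilibrium”.

The flask gives 52.5 % at 2.5 h, 49.7 % after Friday's and 52.2 % after Tuesday's, with none as the best option; measured from the Q at 2.5 h, Friday's loses 2.8 points and Tuesday's loses 0.27 points.

    X + J → Q + D (k = 0.940 M⁻¹ min⁻¹, Ea = 44.0 kJ mol⁻¹)
    2 X → Z (k = 0.610 M⁻¹ min⁻¹, Ea = 66.0 kJ mol⁻¹)
    J + Q → L + D (k = 0.0240 M⁻¹ min⁻¹, Ea = 52.0 kJ mol⁻¹)
    (constants at 0 °C)

The feed at 150 min is 0.0142 %, less than the reckoned 0.0370 %, and Q is made at 0.0106 of the rate at which it is used up, each taken net. The main reason for the Q missing from the flask at 2.5 h is the step from two X to Z, which accounts for 81 % of what is missing: without that step Q stands at 90.8 % rather than 52.5 %. In the neighbour flask stopped at 40 min, the tail constant counts back from the zeta reading to 4.65 %, and that flask holds 2.86 % of X, still above the margin.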